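The C3 hydroxyl on ring B is cis-1,4 to C7 (the methylene-bearing carbon on spiro C6) and trans to the C2 bromine, which is the imprint of a lactone bridge from C7 to C3. The target is therefore traced back to a C7 carboxylic acid on quaternary C6 of a 4-methylcyclohex-3-ene, itself a Diels–Alder adduct. Bromolactonisation forms the C2–Br and C3–O bonds in one operation and relays the C6 configuration to both new centres through a 2-oxabicyclo[2.2.2]octan-3-one. C8 of an iodoalkyl side chain then attacks the lactone carbonyl, closing ring A and releasing the C3 hydroxyl. Methylenation at C7 and bromination at C10 with inversion complete the route.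

Key step: step 8

Numbering (spiro[5.5]undecane numbering of the target): ring B is C1–C5, C6 is the spiro carbon, ring A is C7–C11; C7 carries the exocyclic methylene, C11 the gem-dimethyl group, C2 and C10 the bromines, C3 the methyl and hydroxyl groups.

Assumption: the (R)-SEGPHOS iridium catalyst (step 1) and the (S)-proline-derived oxazaborolidinium ion (step 6) are taken to give the (R)-carbinol and the (S)-configured quaternary carbon; should either sense prove opposite, the mirror-image ligand or catalyst is used.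

Step 1
Reactants: 1 3-(tert-butyldimethylsilyloxy)propan-1-ol; 2 3-methylbuta-1,2-diene
Product: 3 (3R)-1-(tert-butyldimethylsilyloxy)-4,4-dimethylhex-5-en-3-ol
Conditions: π-allyl iridium C,O-benzoate catalyst (5 mol %; preformed from [Ir(cod)Cl]2, (R)-SEGPHOS [(R)-5,5'-bis(diphenylphosphino)-4,4'-bi-1,3-benzodioxole], 4-cyano-3-nitrobenzoic acid and allyl acetate), 2 (3 equiv), toluene, 50 °C, sealed tube
Reagents that add atoms: none
Why: Iridium-catalysed transfer-hydrogenative carbonyl tert-prenylation: the catalyst dehydrogenates the alcohol to the aldehyde, hydrometallates the allene to a 1,1-dimethylallyl iridium species and adds it through a closed chair transition state, so the chiral bisphosphine sets the C10 carbinol as R at the carbon next to the new gem-dimethyl centre.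

Step 2
Reactants: 3 (3R)-1-(tert-butyldimethylsilyloxy)-4,4-dimethylhex-5-en-3-ol
Product: 4 (3R)-1,3-bis(tert-butyldimethylsilyloxy)-4,4-dimethylhex-5-ene
Conditions: TBSOTf, 2,6-lutidine, CH2Cl2, −78 to 0 °C
Reagents that add atoms: tert-butyldimethylsilyl trifluoromethanesulfonate, CC(C)(C)[Si](C)(C)OS(=O)(=O)C(F)(F)F
Why: Silylation of a hindered secondary alcohol with the silyl triflate and 2,6-lutidine is fast where the chloride would stall, and no stereocentre is touched.

Step 3
Reactants: 4 (3R)-1,3-bis(tert-butyldimethylsilyloxy)-4,4-dimethylhex-5-ene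
Product: 6 (4R)-4,6-bis(tert-butyldimethylsilyloxy)-3,3-dimethylhexan-1-ol, via B-alkyl-9-borabicyclo[3.3.1]nonane 5 (not isolated)
Conditions: 9-borabicyclo[3.3.1]nonane (1.5 equiv), THF, 0 °C to rt; then aq. NaOH, 30 % H2O2, 0 °C to rt
Reagents that add atoms: hydrogen peroxide, OO (oxygen of the new hydroxyl); 9-borabicyclo[3.3.1]nonane, B1C2CCCC1CCC2 (its atoms stay only in intermediate 5)
Why: Brown hydroboration–oxidation: the bulky borane adds boron to the terminal vinyl carbon remote from the quaternary centre and alkaline peroxide replaces boron by hydroxyl with both silyl ethers intact.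

Step 4
Reactants: 6 (4R)-4,6-bis(tert-butyldimethylsilyloxy)-3,3-dimethylhexan-1-ol
Product: 7 (4R)-4,6-bis(tert-butyldimethylsilyloxy)-3,3-dimethylhexanal
Conditions: Dess–Martin periodinane, NaHCO3, CH2Cl2, 0 °C to rt
Reagents that add atoms: none
Why: Dess–Martin oxidation under bicarbonate buffer stops at the aldehyde and is neutral enough for both silyl ethers.

Step 5
Reactants: 7 (4R)-4,6-bis(tert-butyldimethylsilyloxy)-3,3-dimethylhexanal; 8 formaldehyde
Product: 9 (4R)-4,6-bis(tert-butyldimethylsilyloxy)-3,3-dimethyl-2-methylidenehexanal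
Conditions: 8 (37 % aq.), pyrrolidine (10 mol %), propionic acid (10 mol %), i-PrOH, 45 °C
Reagents that add atoms: none
Why: Amine-catalysed Mannich condensation followed by elimination (α-methylenation of an aldehyde): the enamine of 7 attacks the formaldehyde-derived iminium ion and loss of the amine gives the enal, which cannot isomerise because the neighbouring C11 is quaternary.

Step 6
Reactants: 9 (4R)-4,6-bis(tert-butyldimethylsilyloxy)-3,3-dimethyl-2-methylidenehexanal; 10 isoprene (2-methylbuta-1,3-diene)
Product: 11 (1S)-1-[(3R)-3,5-bis(tert-butyldimethylsilyloxy)-2-methylpentan-2-yl]-4-methylcyclohex-3-ene-1-carbaldehyde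
Conditions: (S)-tetrahydro-1-(2-methylphenyl)-3,3-diphenyl-1H,3H-pyrrolo[1,2-c][1,3,2]oxazaborole (20 mol %) activated with HN(SO2CF3)2 (17 mol %), 10 (5 equiv), CH2Cl2, −78 to −40 °C
Reagents that add atoms: none
Why: Catalytic enantioselective Diels–Alder reaction: the protonated oxazaborolidine binds the formyl group of the 2-substituted acrolein and shields one face, isoprene adds with para orientation (ring methyl 1,4 to the formyl-bearing carbon) and the catalyst thereby sets quaternary C6, the minor C6 epimer being a separable diastereomer because C10 is already fixed.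

Step 7
Reactants: 11 (1S)-1-[(3R)-3,5-bis(tert-butyldimethylsilyloxy)-2-methylpentan-2-yl]-4-methylcyclohex-3-ene-1-carbaldehyde
Product: 12 (1S)-1-[(3R)-3,5-bis(tert-butyldimethylsilyloxy)-2-methylpentan-2-yl]-4-methylcyclohex-3-ene-1-carboxylic acid
Conditions: NaClO2, NaH2PO4, 2-methylbut-2-ene, t-BuOH/H2O, 0 °C to rt
Reagents that add atoms: sodium chlorite, [Na+].[O-]Cl=O
Why: Pinnick oxidation turns the hindered non-enolisable aldehyde into the acid while 2-methylbut-2-ene traps hypochlorous acid before it can reach the ring alkene.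

Step 8
Reactants: 12 (1S)-1-[(3R)-3,5-bis(tert-butyldimethylsilyloxy)-2-methylpentan-2-yl]-4-methylcyclohex-3-ene-1-carboxylic acid
Product: 13 (1R,4S,6R)-6-bromo-4-[(3R)-3,5-bis(tert-butyldimethylsilyloxy)-2-methylpentan-2-yl]-1-methyl-2-oxabicyclo[2.2.2]octan-3-one
Conditions: NBS (1.1 equiv), NaHCO3 (2 equiv), MeCN, 0 °C, dark
Reagents that add atoms: N-bromosuccinimide, O=C1CCC(=O)N1Br
Why: NBS delivers electrophilic bromine reversibly to either face of the C2=C3 alkene, but only the bromonium ion anti to the axial C6 carboxylate is captured, the carboxylate oxygen opening it at C3 through a boat-like transition state with anti addition. The closest known reaction type is the halolactonisation of 4-methylcyclohex-3-ene-1-carboxylic acids, which gives bridged δ-lactones by Markovnikov capture. One ring closes, the δ-lactone of the 2-oxabicyclo[2.2.2]octan-3-one, a 6-exo closure when counted through C5–C4 and a 6-endo closure when counted through C1–C2. C3 is set by the tether, which can place oxygen only on the face that carries C7, and C2 by the anti opening, which leaves bromine on the opposite face, so both new centres follow from C6. The step needs attack at tertiary C3 and not at secondary C2 (the γ-lactone of a 6-oxabicyclo[3.2.1]octane), and the C3 methyl group secures this by localising the positive charge at C3. Chemoselectivity is secured because the side chain holds only silyl ethers, with no second alkene and no free nucleophile.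

Step 9
Reactants: 13 (1R,4S,6R)-6-bromo-4-[(3R)-3,5-bis(tert-butyldimethylsilyloxy)-2-methylpentan-2-yl]-1-methyl-2-oxabicyclo[2.2.2]octan-3-one
Product: 14 (1R,4S,6R)-6-bromo-4-[(3R)-3-(tert-butyldimethylsilyloxy)-5-hydroxy-2-methylpentan-2-yl]-1-methyl-2-oxabicyclo[2.2.2]octan-3-one
Conditions: HF·pyridine, pyridine, THF, 0 °C
Reagents that add atoms: none
Why: Fluoride desilylation under steric control: buffered HF·pyridine cleaves the unhindered primary silyl ether and leaves the secondary one beside quaternary C11, the lactone and the bromide untouched.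

Step 10
Reactants: 14 (1R,4S,6R)-6-bromo-4-[(3R)-3-(tert-butyldimethylsilyloxy)-5-hydroxy-2-methylpentan-2-yl]-1-methyl-2-oxabicyclo[2.2.2]octan-3-one
Product: 15 (1R,4S,6R)-6-bromo-4-[(3R)-3-(tert-butyldimethylsilyloxy)-5-iodo-2-methylpentan-2-yl]-1-methyl-2-oxabicyclo[2.2.2]octan-3-one
Conditions: I2, PPh3, imidazole, CH2Cl2, 0 °C to rt, dark
Reagents that add atoms: iodine, II
Why: Appel-type iodination (Garegg–Samuelsson conditions): the primary alkoxyphosphonium ion is displaced by iodide in an SN2 reaction under near-neutral conditions that spare the lactone and the secondary bromide.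

Step 11
Reactants: 15 (1R,4S,6R)-6-bromo-4-[(3R)-3-(tert-butyldimethylsilyloxy)-5-iodo-2-methylpentan-2-yl]-1-methyl-2-oxabicyclo[2.2.2]octan-3-one
Product: 16 (2R,3R,6S,10R)-2-bromo-10-(tert-butyldimethylsilyloxy)-3-hydroxy-3,11,11-trimethylspiro[5.5]undecan-7-one
Conditions: SmI2 (2.5 equiv), Fe(PhCOCHCOPh)3 (2 mol %), THF, −30 to 0 °C; then pH 7 phosphate buffer
Reagents that add atoms: none
Why: Samarium Barbier-type intramolecular nucleophilic acyl substitution: samarium diiodide with the iron catalyst reduces the primary C–I bond well below the temperature at which the secondary C–Br bond reacts, the C8 organosamarium adds in 6-exo fashion to the lactone carbonyl C7 to close ring A, and the bridged hemiketalate, which shields the carbonyl from a second addition, collapses to the C7 ketone with release of the C3 oxygen as the alkoxide.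

Step 12
Reactants: 16 (2R,3R,6S,10R)-2-bromo-10-(tert-butyldimethylsilyloxy)-3-hydroxy-3,11,11-trimethylspiro[5.5]undecan-7-one
Product: 17 (2R,3R,6R,10R)-2-bromo-10-(tert-butyldimethylsilyloxy)-3,11,11-trimethyl-7-methylidenespiro[5.5]undecan-3-ol
Conditions: Cp2Ti(μ-CH2)(μ-Cl)AlMe2 (3 equiv), pyridine (cat.), THF/toluene, −40 °C to rt; then aq. NaHCO3
Reagents that add atoms: Tebbe reagent Cp2Ti(μ-CH2)(μ-Cl)AlMe2, C[Al-]1(C)C[Ti](C2C=CC=C2)(C2C=CC=C2)[Cl+]1
Why: Tebbe methylenation: the small, non-basic titanium methylidene adds to the ketone flanked by quaternary C6 through an oxatitanacyclobutane without enolisation or epoxide closure of the bromohydrin, one extra equivalent being spent on the free hydroxyl.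

Step 13
Reactants: 17 (2R,3R,6R,10R)-2-bromo-10-(tert-butyldimethylsilyloxy)-3,11,11-trimethyl-7-methylidenespiro[5.5]undecan-3-ol
Product: 18 (2R,3R,6R,10R)-2-bromo-3,11,11-trimethyl-7-methylidenespiro[5.5]undecane-3,10-diol
Conditions: HF·pyridine (excess), THF, 0 °C to rt
Reagents that add atoms: none
Why: Fluoride desilylation with HF·pyridine removes the remaining hindered silyl ether under mildly acidic conditions, which avoids the C3 alkoxide that a basic fluoride source could drive onto C2.

Step 14
Reactants: 18 (2R,3R,6R,10R)-2-bromo-3,11,11-trimethyl-7-methylidenespiro[5.5]undecane-3,10-diol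
Product: 19 (2R,3R,6R,10S)-2,10-dibromo-3,11,11-trimethyl-7-methylidenespiro[5.5]undecan-3-ol (CNP0114057.1)
Conditions: CBr4 (4 equiv), P(n-C8H17)3 (4 equiv), 1-methylcyclohexene (acid trap), toluene, 70 °C, dark
Reagents that add atoms: carbon tetrabromide, BrC(Br)(Br)Br
Why: Appel bromination with a small, strongly nucleophilic trialkylphosphine: bromide displaces the C10 alkoxyphosphonium group by SN2 with inversion to give the (S)-bromide, while the tertiary C3 hydroxyl, crowded and inductively deactivated by the C2 bromine, is expected to stay free.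

Compound list
1 | 3-(tert-butyldimethylsilyloxy)propan-1-ol | OCCCO[Si](C)(C)C(C)(C)C | starting material
2 | 3-methylbuta-1,2-diene | C=C=C(C)C | starting material
3 | (3R)-1-(tert-butyldimethylsilyloxy)-4,4-dimethylhex-5-en-3-ol | C=CC(C)(C)[C@H](O)CCO[Si](C)(C)C(C)(C)C | intermediate
4 | (3R)-1,3-bis(tert-butyldimethylsilyloxy)-4,4-dimethylhex-5-ene | C=CC(C)(C)[C@H](O[Si](C)(C)C(C)(C)C)CCO[Si](C)(C)C(C)(C)C | intermediate
5 | 9-[(4R)-4,6-bis(tert-butyldimethylsilyloxy)-3,3-dimethylhexyl]-9-borabicyclo[3.3.1]nonane (B-alkyl-9-borabicyclo[3.3.1]nonane, not isolated) | CC(C)(CCB1C2CCCC1CCC2)[C@H](O[Si](C)(C)C(C)(C)C)CCO[Si](C)(C)C(C)(C)C | intermediate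
6 | (4R)-4,6-bis(tert-butyldimethylsilyloxy)-3,3-dimethylhexan-1-ol | OCCC(C)(C)[C@H](O[Si](C)(C)C(C)(C)C)CCO[Si](C)(C)C(C)(C)C | intermediate
7 | (4R)-4,6-bis(tert-butyldimethylsilyloxy)-3,3-dimethylhexanal | O=CCC(C)(C)[C@H](O[Si](C)(C)C(C)(C)C)CCO[Si](C)(C)C(C)(C)C | intermediate
8 | formaldehyde | C=O | starting material
9 | (4R)-4,6-bis(tert-butyldimethylsilyloxy)-3,3-dimethyl-2-methylidenehexanal | C=C(C=O)C(C)(C)[C@H](O[Si](C)(C)C(C)(C)C)CCO[Si](C)(C)C(C)(C)C | intermediate
10 | isoprene (2-methylbuta-1,3-diene) | C=CC(C)=C | starting material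
11 | (1S)-1-[(3R)-3,5-bis(tert-butyldimethylsilyloxy)-2-methylpentan-2-yl]-4-methylcyclohex-3-ene-1-carbaldehyde | O=C[C@]1(CCC(C)=CC1)C(C)(C)[C@H](O[Si](C)(C)C(C)(C)C)CCO[Si](C)(C)C(C)(C)C | intermediate
12 | (1S)-1-[(3R)-3,5-bis(tert-butyldimethylsilyloxy)-2-methylpentan-2-yl]-4-methylcyclohex-3-ene-1-carboxylic acid | OC(=O)[C@]1(CCC(C)=CC1)C(C)(C)[C@H](O[Si](C)(C)C(C)(C)C)CCO[Si](C)(C)C(C)(C)C | intermediate
13 | (1R,4S,6R)-6-bromo-4-[(3R)-3,5-bis(tert-butyldimethylsilyloxy)-2-methylpentan-2-yl]-1-methyl-2-oxabicyclo[2.2.2]octan-3-one (lactone oxygen on C3 on the face of C7, bromine on C2 on the opposite face) | CC(C)(C)[Si](C)(C)OCC[C@@H](O[Si](C)(C)C(C)(C)C)C(C)(C)[C@@]12CC[C@@](C)(OC1=O)[C@H](Br)C2 | intermediate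
14 | (1R,4S,6R)-6-bromo-4-[(3R)-3-(tert-butyldimethylsilyloxy)-5-hydroxy-2-methylpentan-2-yl]-1-methyl-2-oxabicyclo[2.2.2]octan-3-one | OCC[C@@H](O[Si](C)(C)C(C)(C)C)C(C)(C)[C@@]12CC[C@@](C)(OC1=O)[C@H](Br)C2 | intermediate
15 | (1R,4S,6R)-6-bromo-4-[(3R)-3-(tert-butyldimethylsilyloxy)-5-iodo-2-methylpentan-2-yl]-1-methyl-2-oxabicyclo[2.2.2]octan-3-one | ICC[C@@H](O[Si](C)(C)C(C)(C)C)C(C)(C)[C@@]12CC[C@@](C)(OC1=O)[C@H](Br)C2 | intermediate
16 | (2R,3R,6S,10R)-2-bromo-10-(tert-butyldimethylsilyloxy)-3-hydroxy-3,11,11-trimethylspiro[5.5]undecan-7-one | O=C1CC[C@@H](O[Si](C)(C)C(C)(C)C)C(C)(C)[C@@]12CC[C@@](C)(O)[C@H](Br)C2 | intermediate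
17 | (2R,3R,6R,10R)-2-bromo-10-(tert-butyldimethylsilyloxy)-3,11,11-trimethyl-7-methylidenespiro[5.5]undecan-3-ol | C=C1CC[C@@H](O[Si](C)(C)C(C)(C)C)C(C)(C)[C@@]12CC[C@@](C)(O)[C@H](Br)C2 | intermediate
18 | (2R,3R,6R,10R)-2-bromo-3,11,11-trimethyl-7-methylidenespiro[5.5]undecane-3,10-diol | C=C1CC[C@@H](O)C(C)(C)[C@@]12CC[C@@](C)(O)[C@H](Br)C2 | intermediate
19 | (2R,3R,6R,10S)-2,10-dibromo-3,11,11-trimethyl-7-methylidenespiro[5.5]undecan-3-ol (CNP0114057.1) | C=C1CC[C@H](Br)C(C)(C)[C@@]12CC[C@@](C)(O)[C@H](Br)C2 | target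

Total step count: 14
Longest linear sequence: 14 steps (from 1 to 19; 2, 8 and 10 enter as purchased one-step partners)

Steps most likely to fail

Step 14. The displacement at neopentylic C10 is slow, so the excess bromophosphonium reagent may also activate the tertiary C3 hydroxyl (dehydration or exchange) before substitution at C10 is complete. The fallback sets out from 17 and caps the tertiary hydroxyl first. Acetylation (Ac2O, DMAP, Et3N, CH2Cl2, rt to 40 °C) should give the tertiary acetate F1. HF·pyridine in THF then frees C10 to give the hydroxy acetate F2. The same trialkylphosphine Appel bromination, now free to run hotter and longer, should give the dibromo acetate F3 with inversion at C10. Reductive removal of the acetate with i-Bu2AlH in CH2Cl2 at −78 °C returns the route at 19.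

Step 11. Electron transfer to the secondary C2–Br bond, followed by expulsion of the carboxylate and loss of the bridge, may compete with reduction of the primary iodide; the organosamarium may also be protonated before it reaches the crowded carbonyl. The fallback sets out from 15 and replaces the reductive closure by a stabilised-carbanion acylation. Displacement of iodide with PhSO2Na in DMF at rt should give the phenyl sulfone F4. Lithium diisopropylamide (2.2 equiv, THF, −78 °C, cold quench with acetic acid) generates the α-sulfonyl carbanion at C8, which acylates on the lactone carbonyl in a Claisen-type 6-exo closure to give the β-keto sulfone F5 with the C3 hydroxyl released. Desulfonylation with aluminium amalgam in wet THF returns the route at 16.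

Step 6. The α-tert-alkyl group crowds the catalyst-bound enal, so turnover may be slow and facial discrimination weak. The fallback sets out from 9 and 10 and gives up catalyst control: stoichiometric Me2AlCl in CH2Cl2 at −78 to −20 °C should promote the para-selective cycloaddition with both C6 configurations formed. Because C10 is already fixed, the unwanted adduct, the C6-epimeric aldehyde F6, is a diastereomer and is removed by chromatography. The route is rejoined at 11.

Further compounds
F1 | step 14 | (2R,3R,6R,10R)-2-bromo-10-(tert-butyldimethylsilyloxy)-3,11,11-trimethyl-7-methylidenespiro[5.5]undecan-3-yl acetate | C=C1CC[C@@H](O[Si](C)(C)C(C)(C)C)C(C)(C)[C@@]12CC[C@@](C)(OC(C)=O)[C@H](Br)C2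
F2 | step 14 | (2R,3R,6R,10R)-2-bromo-10-hydroxy-3,11,11-trimethyl-7-methylidenespiro[5.5]undecan-3-yl acetate | C=C1CC[C@@H](O)C(C)(C)[C@@]12CC[C@@](C)(OC(C)=O)[C@H](Br)C2
F3 | step 14 | (2R,3R,6R,10S)-2,10-dibromo-3,11,11-trimethyl-7-methylidenespiro[5.5]undecan-3-yl acetate | C=C1CC[C@H](Br)C(C)(C)[C@@]12CC[C@@](C)(OC(C)=O)[C@H](Br)C2
F4 | step 11 | (1R,4S,6R)-6-bromo-4-[(3R)-3-(tert-butyldimethylsilyloxy)-2-methyl-5-(phenylsulfonyl)pentan-2-yl]-1-methyl-2-oxabicyclo[2.2.2]octan-3-one | O=S(=O)(CC[C@@H](O[Si](C)(C)C(C)(C)C)C(C)(C)[C@@]12CC[C@@](C)(OC1=O)[C@H](Br)C2)c1ccccc1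
F5 | step 11 | (2R,3R,6S,10R)-2-bromo-10-(tert-butyldimethylsilyloxy)-3-hydroxy-3,11,11-trimethyl-8-(phenylsulfonyl)spiro[5.5]undecan-7-one (mixture at C8) | O=C1C(S(=O)(=O)c2ccccc2)C[C@@H](O[Si](C)(C)C(C)(C)C)C(C)(C)[C@@]13CC[C@@](C)(O)[C@H](Br)C3
F6 | step 6 | (1R)-1-[(3R)-3,5-bis(tert-butyldimethylsilyloxy)-2-methylpentan-2-yl]-4-methylcyclohex-3-ene-1-carbaldehyde | O=C[C@@]1(CCC(C)=CC1)C(C)(C)[C@H](O[Si](C)(C)C(C)(C)C)CCO[Si](C)(C)C(C)(C)C
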